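**Assumption:** MOMCl, iPr2NCOCl, (+)-sparteine, Cp2TiMe2, B2pin2 and similar items are bought and used as reagents; the carbon building blocks are resorcinol, oxirane, 2,2-dimethylcyclopentanone and catechol.

**Retrosynthetic overview**
1. Target ⇐ global MOM removal of flavone 21 ⇐ carbonylative Sonogashira annulation of o-iodophenol 15 (A ring + terpenoid) with alkyne 20 (B ring, from catechol); the pyranone ring is formed last.
2. 15 ⇐ arene 12 by sterically controlled Ir C–H borylation/oxidation (third A-ring oxygen) and ortho-iodination.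
3. trans-Hydroxycyclohexane of 12 ⇐ exocyclic alkene 11 (Markovnikov hydration) ⇐ ketone 10 (methylenation).
4. Ketone 10 ⇐ one-carbon ring expansion (1,2-alkyl shift) of 2,2-dimethylcyclopentanone by a sparteine-derived lithiated carbamate that carries the ArCH2 unit; this makes the cyclohexane ring and sets the ring CH stereocentre.
5. Carbamate 6 ⇐ resorcinol bis-MOM ether (ortho-lithiation) + oxirane. Ring order: A ring (resorcinol) → cyclohexane (ring expansion) → pyranone (annulation).

**Route**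

Step 1
Reactants: 1 resorcinol (benzene-1,3-diol)
Product: 2 1,3-bis(methoxymethoxy)benzene
Conditions: NaH, MOMCl, DMF, 0 °C → rt
Reagents that add atoms: chloromethyl methyl ether COCCl
Why: Double Williamson O-alkylation of the phenoxides; MOM directs the ortho-lithiation of step 2, survives the organometallic steps and is removed at the end without protic acid.

Step 2
Reactants: 2 1,3-bis(methoxymethoxy)benzene; 3 oxirane
Product: 6 2-[2,6-bis(methoxymethoxy)phenyl]ethyl N,N-diisopropylcarbamate, via aryllithium 4 (not isolated), via lithium alkoxide 5 (not isolated)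
Conditions: n-BuLi, THF, 0 °C → rt; oxirane, CuI (10 mol%), −30 °C → rt; iPr2NCOCl, 60 °C
Reagents that add atoms: N,N-diisopropylcarbamoyl chloride CC(C)N(C(C)C)C(Cl)=O
Why: Directed ortho-metalation occurs at C2 between the two OMOM groups, the aryl nucleophile opens oxirane by SN2, and the lithium alkoxide is O-carbamoylated in the same pot to install the Hoppe directing/leaving group.

Step 3
Reactants: 6 2-[2,6-bis(methoxymethoxy)phenyl]ethyl N,N-diisopropylcarbamate; 7 2,2-dimethylcyclopentan-1-one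
Product: 10 (2S)-2-{[2,6-bis(methoxymethoxy)phenyl]methyl}-3,3-dimethylcyclohexan-1-one, via lithiated carbamate 8 (not isolated), via alkoxide adduct 9 (not isolated)
Conditions: s-BuLi, (+)-sparteine, Et2O, −78 °C, 5 h; 7, −78 °C; Et2AlCl (3 equiv), −78 → 0 °C
Reagents that add atoms: none
Why: Proposed new method: s-BuLi/(+)-sparteine removes the pro-R α-proton of 6 to give the configurationally stable (R)-α-lithio carbamate 8 (Hoppe deprotonation), which adds to ketone 7 with retention to give alkoxide 9; Li→Al exchange with Et2AlCl makes the alkoxide oxygen the electron push and, by binding the carbamate C=O, makes OCb a leaving group, so the antiperiplanar, more electron-rich ring bond C1–C(CH3)2 migrates to the carbamate carbon with inversion (semipinacol-type 1,2-alkyl shift), which expands cyclopentane to cyclohexanone, erases the carbinol centre and sets the (S) α-centre; the closest known reactions are the organoaluminium-promoted pinacol-type rearrangement of β-mesyloxy alcohols, Tiffeneau–Demjanov and β-oxido-carbenoid ring expansions, and the 1,2-metallate shift of boronate complexes of lithiated carbamates, whereas an alkoxide-driven 1,2-shift onto a sparteine-derived carbamate carbon is, to my knowledge, not yet reported.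

Step 4
Reactants: 10 (2S)-2-{[2,6-bis(methoxymethoxy)phenyl]methyl}-3,3-dimethylcyclohexan-1-one
Product: 11 2-{[(1S)-2,2-dimethyl-6-methylidenecyclohexyl]methyl}-1,3-bis(methoxymethoxy)benzene
Conditions: Cp2TiMe2, toluene/THF, 65 °C, dark
Reagents that add atoms: dimethyltitanocene C[Ti](C)(C1C=CC=C1)C1C=CC=C1
Why: Petasis methylenation is non-basic, so the enolisable α-stereocentre is not epimerised, and it still olefinates the hindered ketone.

Step 5
Reactants: 11 2-{[(1S)-2,2-dimethyl-6-methylidenecyclohexyl]methyl}-1,3-bis(methoxymethoxy)benzene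
Product: 12 (1S,2S)-2-{[2,6-bis(methoxymethoxy)phenyl]methyl}-1,3,3-trimethylcyclohexan-1-ol
Conditions: Co(acac)2 (20 mol%), PhSiH3, O2 (1 atm), THF/i-PrOH, rt
Reagents that add atoms: dioxygen O=O
Why: Mukaiyama hydration (Co–H hydrogen-atom transfer, then O2 capture of the tertiary radical) is Markovnikov; in the chair with CH2Ar equatorial the axial face is blocked by the syn-axial C3 methyl, so oxygen enters equatorially and the new OH ends trans to CH2Ar (1S), as in equatorial oxygenation of exocyclic drimane/labdane alkenes.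

Step 6
Reactants: 12 (1S,2S)-2-{[2,6-bis(methoxymethoxy)phenyl]methyl}-1,3,3-trimethylcyclohexan-1-ol
Product: 14 4-{[(1S,2S)-2-hydroxy-2,6,6-trimethylcyclohexyl]methyl}-3,5-bis(methoxymethoxy)phenol, via arylboronate 13 (not isolated)
Conditions: [Ir(OMe)(cod)]2 (1.5 mol%), dtbpy, B2pin2, THF, 80 °C; then aq. NaOH, H2O2, 0 °C → rt
Reagents that add atoms: hydrogen peroxide OO
Why: Sterically controlled Ir-catalysed C–H borylation takes the only arene C–H without an ortho substituent (para to the alkyl group, meta to both OMOM groups), and C–B oxidation then gives the phloroglucinol oxygen pattern.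

Step 7
Reactants: 14 4-{[(1S,2S)-2-hydroxy-2,6,6-trimethylcyclohexyl]methyl}-3,5-bis(methoxymethoxy)phenol
Product: 15 4-{[(1S,2S)-2-hydroxy-2,6,6-trimethylcyclohexyl]methyl}-2-iodo-3,5-bis(methoxymethoxy)phenol
Conditions: NIS (1.0 equiv), MeCN, −20 → 0 °C
Reagents that add atoms: N-iodosuccinimide O=C1CCC(=O)N1I
Why: Electrophilic aromatic iodination of a phloroglucinol-type phenol; the two free positions are equivalent and both ortho to OH, so one equivalent gives a single mono-iodide.

Step 8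
Reactants: 16 catechol (benzene-1,2-diol)
Product: 17 1-(3,4-dihydroxyphenyl)ethan-1-one
Conditions: AcOH, BF3·OEt2, 90 °C; aq. NaOAc
Reagents that add atoms: acetic acid CC(=O)O
Why: Friedel–Crafts (Nencki-type) C-acetylation of catechol occurs para to one hydroxyl.

Step 9
Reactants: 17 1-(3,4-dihydroxyphenyl)ethan-1-one
Product: 18 1-[3,4-bis(methoxymethoxy)phenyl]ethan-1-one
Conditions: MOMCl, i-Pr2NEt, CH2Cl2, 0 °C → rt
Reagents that add atoms: chloromethyl methyl ether COCCl
Why: Williamson-type MOM protection gives the B ring the same protecting group as the A ring.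

Step 10
Reactants: 18 1-[3,4-bis(methoxymethoxy)phenyl]ethan-1-one
Product: 20 4-ethynyl-1,2-bis(methoxymethoxy)benzene, via enol phosphate 19 (not isolated)
Conditions: LDA (1.1 equiv), THF, −78 °C; ClP(O)(OEt)2, −78 °C → rt; LDA (2.3 equiv), −78 °C → rt
Reagents that add atoms: none
Why: Negishi one-pot ketone-to-alkyne conversion: O-phosphorylation of the kinetic enolate, then LDA-induced elimination of diethyl phosphate.

Step 11
Reactants: 15 4-{[(1S,2S)-2-hydroxy-2,6,6-trimethylcyclohexyl]methyl}-2-iodo-3,5-bis(methoxymethoxy)phenol; 20 4-ethynyl-1,2-bis(methoxymethoxy)benzene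
Product: 21 2-[3,4-bis(methoxymethoxy)phenyl]-6-{[(1S,2S)-2-hydroxy-2,6,6-trimethylcyclohexyl]methyl}-5,7-bis(methoxymethoxy)-4H-chromen-4-one
Conditions: PdCl2(dppf) (5 mol%), Et2NH, CO (3 atm), DMF, 70 °C
Reagents that add atoms: carbon monoxide [C-]#[O+]
Why: Carbonylative Sonogashira coupling gives the o-hydroxyaryl ynone, which Et2NH converts by conjugate addition and 6-endo addition–elimination into the pyranone ring (flavone, not aurone); the basic medium leaves the tertiary alcohol and MOM groups untouched.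

Step 12
Reactants: 21 2-[3,4-bis(methoxymethoxy)phenyl]-6-{[(1S,2S)-2-hydroxy-2,6,6-trimethylcyclohexyl]methyl}-5,7-bis(methoxymethoxy)-4H-chromen-4-one
Product: 23 2-(3,4-dihydroxyphenyl)-5,7-dihydroxy-6-{[(1S,2S)-2-hydroxy-2,6,6-trimethylcyclohexyl]methyl}-4H-chromen-4-one (target CNP0257603.1), via pentakis-TMS ether 22 (not isolated)
Conditions: TMSOTf, 2,2′-bipyridyl, CH2Cl2, 0 °C → rt; then H2O/MeOH, citric acid, rt
Reagents that add atoms: none
Why: TMSOTf/2,2′-bipyridyl converts aryl MOM ethers into aryl TMS ethers without free protic acid (the tertiary alcohol is only silylated), and mild aqueous citric acid then cleaves all O–Si bonds, so the tertiary alcohol is not ionised and cannot cyclise onto the flanking phenols.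

**Compound list**
1 | resorcinol (benzene-1,3-diol) | Oc1cccc(O)c1 | starting material
2 | 1,3-bis(methoxymethoxy)benzene | COCOc1cccc(OCOC)c1 | intermediate
3 | oxirane | C1CO1 | starting material
4 | [2,6-bis(methoxymethoxy)phenyl]lithium | [Li]c1c(OCOC)cccc1OCOC | intermediate
5 | lithium 2-[2,6-bis(methoxymethoxy)phenyl]ethan-1-olate | [Li]OCCc1c(OCOC)cccc1OCOC | intermediate
6 | 2-[2,6-bis(methoxymethoxy)phenyl]ethyl N,N-diisopropylcarbamate | CC(C)N(C(C)C)C(=O)OCCc1c(OCOC)cccc1OCOC | intermediate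
7 | 2,2-dimethylcyclopentan-1-one | CC1(C)CCCC1=O | starting material
8 | (1R)-2-[2,6-bis(methoxymethoxy)phenyl]-1-lithioethyl N,N-diisopropylcarbamate, (+)-sparteine complex | [Li][C@@H](OC(=O)N(C(C)C)C(C)C)Cc1c(OCOC)cccc1OCOC | intermediate
9 | lithium 1-[(1S)-2-[2,6-bis(methoxymethoxy)phenyl]-1-(diisopropylcarbamoyloxy)ethyl]-2,2-dimethylcyclopentan-1-olate (both carbinol epimers) | CC1(C)CCCC1(O[Li])[C@@H](OC(=O)N(C(C)C)C(C)C)Cc1c(OCOC)cccc1OCOC | intermediate
10 | (2S)-2-{[2,6-bis(methoxymethoxy)phenyl]methyl}-3,3-dimethylcyclohexan-1-one | CC1(C)CCCC(=O)[C@H]1Cc1c(OCOC)cccc1OCOC | intermediate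
11 | 2-{[(1S)-2,2-dimethyl-6-methylidenecyclohexyl]methyl}-1,3-bis(methoxymethoxy)benzene | CC1(C)CCCC(=C)[C@H]1Cc1c(OCOC)cccc1OCOC | intermediate
12 | (1S,2S)-2-{[2,6-bis(methoxymethoxy)phenyl]methyl}-1,3,3-trimethylcyclohexan-1-ol (OH trans to CH2Ar) | CC1(C)CCC[C@](C)(O)[C@H]1Cc1c(OCOC)cccc1OCOC | intermediate
13 | (1S,2S)-2-{[2,6-bis(methoxymethoxy)-4-(4,4,5,5-tetramethyl-1,3,2-dioxaborolan-2-yl)phenyl]methyl}-1,3,3-trimethylcyclohexan-1-ol | CC1(C)CCC[C@](C)(O)[C@H]1Cc1c(OCOC)cc(B2OC(C)(C)C(C)(C)O2)cc1OCOC | intermediate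
14 | 4-{[(1S,2S)-2-hydroxy-2,6,6-trimethylcyclohexyl]methyl}-3,5-bis(methoxymethoxy)phenol | CC1(C)CCC[C@](C)(O)[C@H]1Cc1c(OCOC)cc(O)cc1OCOC | intermediate
15 | 4-{[(1S,2S)-2-hydroxy-2,6,6-trimethylcyclohexyl]methyl}-2-iodo-3,5-bis(methoxymethoxy)phenol | CC1(C)CCC[C@](C)(O)[C@H]1Cc1c(OCOC)cc(O)c(I)c1OCOC | intermediate
16 | catechol (benzene-1,2-diol) | Oc1ccccc1O | starting material
17 | 1-(3,4-dihydroxyphenyl)ethan-1-one | CC(=O)c1ccc(O)c(O)c1 | intermediate
18 | 1-[3,4-bis(methoxymethoxy)phenyl]ethan-1-one | CC(=O)c1ccc(OCOC)c(OCOC)c1 | intermediate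
19 | 1-[3,4-bis(methoxymethoxy)phenyl]ethenyl diethyl phosphate | C=C(OP(=O)(OCC)OCC)c1ccc(OCOC)c(OCOC)c1 | intermediate
20 | 4-ethynyl-1,2-bis(methoxymethoxy)benzene | C#Cc1ccc(OCOC)c(OCOC)c1 | intermediate
21 | 2-[3,4-bis(methoxymethoxy)phenyl]-6-{[(1S,2S)-2-hydroxy-2,6,6-trimethylcyclohexyl]methyl}-5,7-bis(methoxymethoxy)-4H-chromen-4-one | CC1(C)CCC[C@](C)(O)[C@H]1Cc1c(OCOC)cc2oc(-c3ccc(OCOC)c(OCOC)c3)cc(=O)c2c1OCOC | intermediate
22 | pentakis(trimethylsilyl) ether of 23 (four aryl O–TMS and the tertiary O–TMS) | CC1(C)CCC[C@](C)(O[Si](C)(C)C)[C@H]1Cc1c(O[Si](C)(C)C)cc2oc(-c3ccc(O[Si](C)(C)C)c(O[Si](C)(C)C)c3)cc(=O)c2c1O[Si](C)(C)C | intermediate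
23 | 2-(3,4-dihydroxyphenyl)-5,7-dihydroxy-6-{[(1S,2S)-2-hydroxy-2,6,6-trimethylcyclohexyl]methyl}-4H-chromen-4-one | CC1(C)CCC[C@](C)(O)[C@H]1Cc1c(O)cc2oc(-c3ccc(O)c(O)c3)cc(=O)c2c1O | target

**Totals**
Total steps: 12. Longest linear sequence: 9 (steps 1–7, 11, 12, from resorcinol).

**Three steps most likely to fail**

Step 3 (the proposed ring expansion). The risks are epoxide closure or carbamoyl transfer in alkoxide 9, migration of the ring CH2 instead of C(CH3)2, and ring lithiation ortho to OMOM during the deprotonation. The fallback uses known chemistry only, sets out from 6 and 7 and returns at 10. The (+)-sparteine lithiation of 6 and addition to 7 are run as in step 3 but quenched with MeOH at −78 °C, giving (1S)-2-[2,6-bis(methoxymethoxy)phenyl]-1-(1-hydroxy-2,2-dimethylcyclopentyl)ethyl N,N-diisopropylcarbamate F1 (both carbinol epimers; that centre is destroyed later). LiAlH4 in refluxing THF removes the carbamoyl group to give 1-[(1S)-2-[2,6-bis(methoxymethoxy)phenyl]-1-hydroxyethyl]-2,2-dimethylcyclopentan-1-ol F2. MsCl/Et3N at 0 °C sulfonylates only the secondary hydroxyl to give (1S)-2-[2,6-bis(methoxymethoxy)phenyl]-1-(1-hydroxy-2,2-dimethylcyclopentyl)ethyl methanesulfonate F3. Et3Al in CH2Cl2 at −78 °C then effects the established organoaluminium-promoted pinacol-type 1,2-shift with inversion, giving ketone 10.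

Step 5 (diastereoselectivity of the radical hydration). The risk is a poor ratio at the new carbinol centre. The fallback sets out from 11 and returns at 12. mCPBA/NaHCO3 in CH2Cl2 at 0 °C epoxidises the exocyclic alkene from the equatorial side to give (3S,4S)-4-{[2,6-bis(methoxymethoxy)phenyl]methyl}-5,5-dimethyl-1-oxaspiro[2.5]octane F4, which can be purified from its epimer. LiAlH4 in THF opens it at the CH2 terminus to give 12.

Step 11 (carbonylative annulation). The risks are slow oxidative addition to the hindered, electron-rich iodide and aurone formation. The fallback sets out from 14 and 20 and returns at 21. MgCl2/Et3N/paraformaldehyde in MeCN ortho-formylates 14 to 2-hydroxy-5-{[(1S,2S)-2-hydroxy-2,6,6-trimethylcyclohexyl]methyl}-4,6-bis(methoxymethoxy)benzaldehyde F5. Excess lithium acetylide of 20 (n-BuLi, THF, −78 °C) adds to give the propargylic alcohol 3-[3,4-bis(methoxymethoxy)phenyl]-1-{2-hydroxy-5-{[(1S,2S)-2-hydroxy-2,6,6-trimethylcyclohexyl]methyl}-4,6-bis(methoxymethoxy)phenyl}prop-2-yn-1-ol F6 (carbinol epimers). MnO2 in CH2Cl2 oxidises it to the ynone 3-[3,4-bis(methoxymethoxy)phenyl]-1-{2-hydroxy-5-{[(1S,2S)-2-hydroxy-2,6,6-trimethylcyclohexyl]methyl}-4,6-bis(methoxymethoxy)phenyl}prop-2-yn-1-one F7, and Et2NH in EtOH closes the pyranone ring (6-endo) to give 21.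

**Further compounds**
F1 | step 3 | (1S)-2-[2,6-bis(methoxymethoxy)phenyl]-1-(1-hydroxy-2,2-dimethylcyclopentyl)ethyl N,N-diisopropylcarbamate | CC1(C)CCCC1(O)[C@@H](OC(=O)N(C(C)C)C(C)C)Cc1c(OCOC)cccc1OCOC
F2 | step 3 | 1-[(1S)-2-[2,6-bis(methoxymethoxy)phenyl]-1-hydroxyethyl]-2,2-dimethylcyclopentan-1-ol | CC1(C)CCCC1(O)[C@@H](O)Cc1c(OCOC)cccc1OCOC
F3 | step 3 | (1S)-2-[2,6-bis(methoxymethoxy)phenyl]-1-(1-hydroxy-2,2-dimethylcyclopentyl)ethyl methanesulfonate | CC1(C)CCCC1(O)[C@@H](OS(C)(=O)=O)Cc1c(OCOC)cccc1OCOC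
F4 | step 5 | (3S,4S)-4-{[2,6-bis(methoxymethoxy)phenyl]methyl}-5,5-dimethyl-1-oxaspiro[2.5]octane | CC1(C)CCC[C@@]2(CO2)[C@H]1Cc1c(OCOC)cccc1OCOC
F5 | step 11 | 2-hydroxy-5-{[(1S,2S)-2-hydroxy-2,6,6-trimethylcyclohexyl]methyl}-4,6-bis(methoxymethoxy)benzaldehyde | CC1(C)CCC[C@](C)(O)[C@H]1Cc1c(OCOC)cc(O)c(C=O)c1OCOC
F6 | step 11 | 3-[3,4-bis(methoxymethoxy)phenyl]-1-{2-hydroxy-5-{[(1S,2S)-2-hydroxy-2,6,6-trimethylcyclohexyl]methyl}-4,6-bis(methoxymethoxy)phenyl}prop-2-yn-1-ol | CC1(C)CCC[C@](C)(O)[C@H]1Cc1c(OCOC)cc(O)c(C(O)C#Cc2ccc(OCOC)c(OCOC)c2)c1OCOC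
F7 | step 11 | 3-[3,4-bis(methoxymethoxy)phenyl]-1-{2-hydroxy-5-{[(1S,2S)-2-hydroxy-2,6,6-trimethylcyclohexyl]methyl}-4,6-bis(methoxymethoxy)phenyl}prop-2-yn-1-one | CC1(C)CCC[C@](C)(O)[C@H]1Cc1c(OCOC)cc(O)c(C(=O)C#Cc2ccc(OCOC)c(OCOC)c2)c1OCOC
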